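## Retrosynthetic overview

1. Target 14 comes from its O4-benzyl ether 13 by hydrogenolysis. Ring A (N1–C2–C3–C4–C4a–C8a) is bought with pyridone 1. Ring B (C4a–C5–C6–C7–C8–C8a) is the only ring built and closes in the penultimate step.
2. Ring B is cut at C8a–C8, which makes 13 an isomer of the monocyclic pyridine aldehyde 11. The closure joins two electrophilic carbons (pyridinium C8a and formyl C8) by turning C8 into a nucleophilic acyl radical. An electron and a proton are then returned, so the carbinol forms directly.
3. Enabling feature: C8a is the only C–H carbon of ring A. It is alpha to N1 and ortho to C4a, which carries the C5 side chain, so after N-protonation it is the one LUMO-rich site that C8 can reach through a six-membered closure. The peri C4–O substituent holds the C5 chain pseudoaxial and relays C5 to C8.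
4. Aldehyde 11 comes from hydroformylation of vinyl compound 10 (adds C8). Compound 10 comes from copper-catalysed asymmetric allylic alkylation of chloride 7 with Grignard reagent 9 (sets C5). Chloride 7 traces back to Suzuki coupling of iodide 3 with boronate 4.
5. Iodide 3 comes from C5 iodination and O4 benzylation of 1.

Key step: step 8

Remark: the locants C2 to C8a are those of the tetrahydroquinoline target and are used for all intermediates.

Assumption: the sense of induction of the phosphoramidite in step 6 is taken by analogy with cinnamyl chloride. Both ligand antipodes are available, and the one that gives (S)-10 is meant.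

## Route

Step 1
Reactants: 1 3-methoxy-2-methylpyridin-4(1H)-one
Product: 2 5-iodo-3-methoxy-2-methylpyridin-4(1H)-one
Conditions: NIS (1.05 equiv), DMF, rt to 50 °C
Reagents that add atoms: N-iodosuccinimide O=C1CCC(=O)N1I
Why: Electrophilic iodination of the N1–C6=C5–C4=O enaminone should occur only at C5, its nucleophilic alpha-carbon, because C3 is blocked by methoxy.

Step 2
Reactants: 2 5-iodo-3-methoxy-2-methylpyridin-4(1H)-one
Product: 3 4-(benzyloxy)-5-iodo-3-methoxy-2-methylpyridine
Conditions: BnBr (1.2 equiv), Ag2CO3 (0.7 equiv), toluene, 80 °C, dark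
Reagents that add atoms: benzyl bromide BrCc1ccccc1
Why: Silver-salt alkylation of an ambident pyridone in a non-polar solvent should occur at oxygen and give the aromatic 4-benzyloxypyridine, which masks the pyridone for steps 3 to 8.

Step 3
Reactants: 3 4-(benzyloxy)-5-iodo-3-methoxy-2-methylpyridine; 4 (E)-3-(4,4,5,5-tetramethyl-1,3,2-dioxaborolan-2-yl)prop-2-en-1-ol
Product: 5 (E)-3-[4-(benzyloxy)-5-methoxy-6-methylpyridin-3-yl]prop-2-en-1-ol
Conditions: PdCl2(dppf) (3 mol %), K2CO3 (2.5 equiv), dioxane/H2O 4:1, 80 °C
Reagents that add atoms: none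
Why: In this Suzuki–Miyaura coupling zerovalent palladium inserts into the C5–I bond and the alkenyl group is transferred with retention of the E geometry, while the free hydroxyl and the benzyl ether are tolerated.

Step 4
Reactants: 5 (E)-3-[4-(benzyloxy)-5-methoxy-6-methylpyridin-3-yl]prop-2-en-1-ol
Product: 7 4-(benzyloxy)-5-[(E)-3-chloroprop-1-en-1-yl]-3-methoxy-2-methylpyridine, via allylic mesylate 6 (not isolated)
Conditions: MsCl (1.1 equiv), LiCl (3 equiv), 2,4,6-collidine (1.2 equiv), DMF, 0 °C; cold work-up, used at once
Reagents that add atoms: lithium chloride [Li+].[Cl-]; methanesulfonyl chloride CS(=O)(=O)Cl (its atoms stay only in 6)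
Why: Mesylation followed by SN2 displacement with chloride at the primary allylic carbon under buffered conditions should give the linear E chloride without allylic transposition and without acid that could cleave the benzyl ether.

Step 5
Reactants: 8 (5-bromopentyl)benzene
Product: 9 5-phenylpentylmagnesium bromide (ether solution, titrated and used as such)
Conditions: Mg turnings (1.2 equiv), I2 (crystal), Et2O, reflux
Reagents that add atoms: magnesium [Mg]
Why: Grignard formation by insertion of magnesium into a primary alkyl bromide that carries no other reactive group.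

Step 6
Reactants: 7 4-(benzyloxy)-5-[(E)-3-chloroprop-1-en-1-yl]-3-methoxy-2-methylpyridine; 9 5-phenylpentylmagnesium bromide
Product: 10 (S)-4-(benzyloxy)-3-methoxy-2-methyl-5-(8-phenyloct-1-en-3-yl)pyridine
Conditions: Cu(O2CC4H3S) (copper thiophene-2-carboxylate, 3 mol %), BINOL-derived N,N-bis[1-(2-methoxyphenyl)ethyl]phosphoramidite (3.3 mol %), CH2Cl2, −78 °C, slow addition of 9 (1.3 equiv)
Reagents that add atoms: none
Why: In this copper-catalysed asymmetric allylic alkylation the ligated alkylcopper adds anti-SN2' to the cinnamyl-type chloride and the sigma-allyl trivalent copper species collapses at the gamma-carbon before it equilibrates, so the branched product should form with the chiral phosphoramidite selecting the alkene face and setting C5 as S.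

Step 7
Reactants: 10 (S)-4-(benzyloxy)-3-methoxy-2-methyl-5-(8-phenyloct-1-en-3-yl)pyridine
Product: 11 (S)-4-[4-(benzyloxy)-5-methoxy-6-methylpyridin-3-yl]-9-phenylnonanal
Conditions: Rh(acac)(CO)2 (1 mol %), Xantphos (3 mol %), CO/H2 (1:1, 20 bar), toluene, 70 °C
Reagents that add atoms: carbon monoxide [C-]#[O+]
Why: In this linear-selective hydroformylation the wide-bite-angle diphosphine and the allylic branching place rhodium on the terminal carbon, CO insertion adds C8 as the formyl group, and under CO pressure beta-hydride elimination towards C5 is slow, so the stereocentre should survive.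

Step 8
Reactants: 11 (S)-4-[4-(benzyloxy)-5-methoxy-6-methylpyridin-3-yl]-9-phenylnonanal
Product: 13 (5S,8R)-4-(benzyloxy)-3-methoxy-2-methyl-5-(5-phenylpentyl)-5,6,7,8-tetrahydroquinolin-8-ol, via enaminol 12 (not isolated)
Conditions: 3,6-di-tert-butyl-9-mesityl-10-phenylacridinium tetrafluoroborate (5 mol %), 1,1'-binaphthyl-2,2'-diyl hydrogen thiophosphate (10 mol %), CF3CO2H (1.5 equiv), CH2Cl2 (0.02 M), 450 nm LED, rt, argon; aq NaHCO3
Reagents that add atoms: none
Why: The photo-excited acridinium oxidises the thiophosphate to a sulfur-centred radical that abstracts the formyl hydrogen of N-protonated 11; the nucleophilic C8 acyl radical (the carbonyl carbon with reversed polarity) adds to the electrophilic C8a of the pyridinium, loss of the C8a proton and a spin-centre shift (proton transfer to the C8 oxygen) give a C8 ketyl-type radical, the acridine radical reduces it to enaminol 12, and C-protonation at C8 gives 13, so the step is an isomerisation that loses no atom. The closest known reaction type is the redox-neutral Minisci-type hydroxyalkylation of isoquinolines, quinolines and pyridines with aliphatic aldehydes under the same acridinium/thiophosphoric acid pair, used here within one molecule. Ring B closes in a six-membered mode that is 6-exo-trig with respect to the C8a=N1 iminium bond, whereas 5-exo ipso attack at C4a would meet a carbon with almost no LUMO coefficient and give an unstabilised spiro radical. The new C8 stereocentre is controlled by C5: allylic 1,3-strain with the peri C4 benzyloxy group holds the phenylpentyl chain pseudoaxial, and the proton should enter the planar C8=C8a enol pseudoaxially on the opposite face, which places the hydroxyl cis to the chain (8R), pseudoequatorial and close to N1. The step needs site selectivity in both the hydrogen abstraction and the radical addition: the hydridic formyl C–H is polarity-matched to the electrophilic sulfur radical while C5–H and the OCH2Ph hydrogens sit on a cationic ring and are mismatched, and C2 (methyl) and C4 (benzyloxy) are blocked, so C8a is the only open alpha or gamma position. C5 is not touched and keeps its S configuration.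

Step 9
Reactants: 13 (5S,8R)-4-(benzyloxy)-3-methoxy-2-methyl-5-(5-phenylpentyl)-5,6,7,8-tetrahydroquinolin-8-ol
Product: 14 (5S,8R)-8-hydroxy-3-methoxy-2-methyl-5-(5-phenylpentyl)-5,6,7,8-tetrahydroquinolin-4(1H)-one (target)
Conditions: H2 (1 atm), Pd/C (10 wt %), EtOH, rt
Reagents that add atoms: none
Why: Hydrogenolysis of the benzyl ether frees the 4-hydroxypyridine, which tautomerises to the 4(1H)-pyridone, while the C8 hydroxyl at the alpha-position of the azine should not be hydrogenolysed under neutral conditions and both stereocentres stay untouched.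

## Compound list

1 | 3-methoxy-2-methylpyridin-4(1H)-one | COc1c(C)[nH]ccc1=O | starting material
2 | 5-iodo-3-methoxy-2-methylpyridin-4(1H)-one | COc1c(C)[nH]cc(I)c1=O | intermediate
3 | 4-(benzyloxy)-5-iodo-3-methoxy-2-methylpyridine | COc1c(C)ncc(I)c1OCc1ccccc1 | intermediate
4 | (E)-3-(4,4,5,5-tetramethyl-1,3,2-dioxaborolan-2-yl)prop-2-en-1-ol | OC/C=C/B1OC(C)(C)C(C)(C)O1 | starting material
5 | (E)-3-[4-(benzyloxy)-5-methoxy-6-methylpyridin-3-yl]prop-2-en-1-ol | COc1c(C)ncc(/C=C/CO)c1OCc1ccccc1 | intermediate
6 | (E)-3-[4-(benzyloxy)-5-methoxy-6-methylpyridin-3-yl]prop-2-en-1-yl methanesulfonate | COc1c(C)ncc(/C=C/COS(C)(=O)=O)c1OCc1ccccc1 | intermediate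
7 | 4-(benzyloxy)-5-[(E)-3-chloroprop-1-en-1-yl]-3-methoxy-2-methylpyridine | COc1c(C)ncc(/C=C/CCl)c1OCc1ccccc1 | intermediate
8 | (5-bromopentyl)benzene | BrCCCCCc1ccccc1 | starting material
9 | 5-phenylpentylmagnesium bromide | Br[Mg]CCCCCc1ccccc1 | intermediate
10 | (S)-4-(benzyloxy)-3-methoxy-2-methyl-5-(8-phenyloct-1-en-3-yl)pyridine | COc1c(C)ncc(c1OCc1ccccc1)[C@@H](CCCCCc1ccccc1)C=C | intermediate
11 | (S)-4-[4-(benzyloxy)-5-methoxy-6-methylpyridin-3-yl]-9-phenylnonanal | COc1c(C)ncc(c1OCc1ccccc1)[C@@H](CCCCCc1ccccc1)CCC=O | intermediate
12 | (S)-4-(benzyloxy)-3-methoxy-2-methyl-5-(5-phenylpentyl)-1,5,6,7-tetrahydroquinolin-8-ol (enaminol) | COC1=C(C)NC2=C(O)CC[C@H](CCCCCc3ccccc3)C2=C1OCc1ccccc1 | intermediate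
13 | (5S,8R)-4-(benzyloxy)-3-methoxy-2-methyl-5-(5-phenylpentyl)-5,6,7,8-tetrahydroquinolin-8-ol | COc1c(C)nc2c(c1OCc1ccccc1)[C@@H](CCCCCc1ccccc1)CC[C@H]2O | intermediate
14 | (5S,8R)-8-hydroxy-3-methoxy-2-methyl-5-(5-phenylpentyl)-5,6,7,8-tetrahydroquinolin-4(1H)-one | COc1c(C)[nH]c2c(c1=O)[C@@H](CCCCCc1ccccc1)CC[C@H]2O | target

## Step count and risks

Total step count: 9.
Longest linear sequence: 8 (steps 1, 2, 3, 4, 6, 7, 8, 9). Step 5 is a one-step side branch.

The three steps most likely to fail are steps 8, 6 and 2.

**Step 8.** On this donor-substituted pyridinium the electron-return leg (spin-centre shift and reduction) may lag behind the radical addition. The protonation at C8 may also proceed with poor facial selectivity.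
- The fallback sets out from 11 and comes back to the route at 13. It separates bond formation from stereocontrol.
- An oxidative intramolecular Minisci acylation (t-BuOOH, FeSO4 cat., CF3CO2H, MeCN, 60 °C) should give the ketone (S)-4-(benzyloxy)-3-methoxy-2-methyl-5-(5-phenylpentyl)-6,7-dihydroquinolin-8(5H)-one F1.
- Asymmetric transfer hydrogenation (RuCl(p-cymene)[(R,R)-TsDPEN], HCO2H/Et3N 5:2, rt) should then reduce F1 to 13 under catalyst control, which is matched with the substrate bias for attack anti to the pseudoaxial chain.

**Step 6.** The pyridine nitrogen may be alkylated by the allylic chloride before the coupling. Its coordination to copper or magnesium may also erode the branched-to-linear ratio and the enantioselectivity.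
- The fallback sets out from 3 and comes back to the route at 10. It replaces catalytic allylic alkylation by reagent-controlled lithiation–borylation.
- Miyaura borylation of 3 (B2pin2, PdCl2(dppf), KOAc, dioxane, 90 °C) should give 4-(benzyloxy)-3-methoxy-2-methyl-5-(4,4,5,5-tetramethyl-1,3,2-dioxaborolan-2-yl)pyridine F2.
- Commercial 6-phenylhexan-1-ol is carbamoylated (i-Pr2NCOCl, Et3N, reflux) to 6-phenylhexyl N,N-diisopropylcarbamate F3.
- Sparteine-mediated asymmetric lithiation of F3 (s-BuLi, (−)-sparteine, Et2O, −78 °C), capture by F2 and 1,2-metallate rearrangement (MgBr2, reflux) should give (R)-4-(benzyloxy)-3-methoxy-2-methyl-5-[6-phenyl-1-(4,4,5,5-tetramethyl-1,3,2-dioxaborolan-2-yl)hexyl]pyridine F4.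
- Zweifel olefination of F4 (CH2=CHMgBr; I2; NaOMe) proceeds with retention at the migrating carbon and should return (S)-10.

**Step 2.** Benzylation may occur at nitrogen, because the oxygen is flanked by iodine and methoxy.
- The fallback sets out from 2 and comes back to the route at 3. It replaces alkylation of the ambident pyridone by nucleophilic aromatic substitution.
- Deoxychlorination (POCl3, 90 °C) should give 4-chloro-5-iodo-3-methoxy-2-methylpyridine F5.
- Sodium benzyloxide (BnOH, NaH, DMF, rt to 60 °C) should displace only the activated C4 chloride and give 3.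

Further compounds
F1 | step 8 | (S)-4-(benzyloxy)-3-methoxy-2-methyl-5-(5-phenylpentyl)-6,7-dihydroquinolin-8(5H)-one | COc1c(C)nc2c(c1OCc1ccccc1)[C@@H](CCCCCc1ccccc1)CCC2=O
F2 | step 6 | 4-(benzyloxy)-3-methoxy-2-methyl-5-(4,4,5,5-tetramethyl-1,3,2-dioxaborolan-2-yl)pyridine | COc1c(C)ncc(B2OC(C)(C)C(C)(C)O2)c1OCc1ccccc1
F3 | step 6 | 6-phenylhexyl N,N-diisopropylcarbamate | CC(C)N(C(C)C)C(=O)OCCCCCCc1ccccc1
F4 | step 6 | (R)-4-(benzyloxy)-3-methoxy-2-methyl-5-[6-phenyl-1-(4,4,5,5-tetramethyl-1,3,2-dioxaborolan-2-yl)hexyl]pyridine | COc1c(C)ncc(c1OCc1ccccc1)[C@@H](CCCCCc1ccccc1)B1OC(C)(C)C(C)(C)O1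
F5 | step 2 | 4-chloro-5-iodo-3-methoxy-2-methylpyridine | COc1c(C)ncc(I)c1Cl
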